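The route rests on cutting the bond between the vinylic CH of the E-trisubstituted olefin C(CH3)=CH and its neighbouring CH2, which is homoallylic to the hydroxymethyl-bearing Z-olefin beside the butenolide ring (a 1,5-diene). The butenolide half can therefore be carried as a γ,δ-unsaturated carboxylic acid with one extra carbon. In one operation a nickel-electrocatalytic decarboxylative alkenylation expels CO2 from its N-hydroxyphthalimide ester and joins the resulting primary radical to the E-alkenyl iodide of the hydroxycyclohexene half, forming the C(sp2)–C(sp3) bond with retention of both olefin geometries and leaving both stereocentres, the ring hydroxyl and the butenolide untouched. The precursors are acid 25 and iodide 9.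

Key step: step 14

Assumption: 1, 2, 10, 11, 16 and 22 are taken as commercial; in step 3 the (R)-catalyst is assigned from the usual CBS model with the alkenyl arm as the large group, and the enantiomeric catalyst is used if the opposite sense is found.

Step 1
Reactants: 1 (4-bromobut-1-yn-1-yl)trimethylsilane; 2 2,6,6-trimethylcyclohex-2-en-1-one
Product: 4 2,6,6-trimethyl-1-[4-(trimethylsilyl)but-3-yn-1-yl]cyclohex-2-en-1-ol (racemic), via alkyllithium 3 (not isolated)
Conditions: Li, Et2O, −10 °C; then 2, −78 °C to 0 °C; aq NH4Cl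
Reagents that add atoms: none
Why: Reductive lithiation of the primary bromide gives alkyllithium 3, which adds 1,2 to the hindered enone (organolithium carbonyl addition); the tertiary carbinol is formed as a racemate and its centre is removed in step 2.

Step 2
Reactants: 4 2,6,6-trimethyl-1-[4-(trimethylsilyl)but-3-yn-1-yl]cyclohex-2-en-1-ol
Product: 5 2,4,4-trimethyl-3-[4-(trimethylsilyl)but-3-yn-1-yl]cyclohex-2-en-1-one
Conditions: pyridinium chlorochromate (C5H5NH)(CrO3Cl), CH2Cl2, rt
Reagents that add atoms: pyridinium chlorochromate [O-][Cr](=O)(=O)Cl.c1cc[nH+]cc1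
Why: Babler–Dauben oxidative transposition: the tertiary allylic chromate ester undergoes a [3,3] shift to the ring CH terminus and is oxidised there, which places the carbonyl next to the methyl-bearing olefin carbon and the side chain next to the gem-dimethyl carbon.

Step 3
Reactants: 5 2,4,4-trimethyl-3-[4-(trimethylsilyl)but-3-yn-1-yl]cyclohex-2-en-1-one
Product: 6 (1S)-2,4,4-trimethyl-3-[4-(trimethylsilyl)but-3-yn-1-yl]cyclohex-2-en-1-ol
Conditions: (R)-2-methyl-CBS-oxazaborolidine (20 mol %), catecholborane, toluene, −78 °C; then MeOH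
Reagents that add atoms: none
Why: Corey–Bakshi–Shibata reduction: the oxazaborolidine–borane complex binds the ketone with the α-methylalkenyl arm as the large group and delivers hydride to one face, which by the usual model should give the (S)-allylic alcohol, while catecholborane at −78 °C leaves the silylalkyne alone.

Step 4
Reactants: 6 (1S)-2,4,4-trimethyl-3-[4-(trimethylsilyl)but-3-yn-1-yl]cyclohex-2-en-1-ol
Product: 7 (1S)-3-(but-3-yn-1-yl)-2,4,4-trimethylcyclohex-2-en-1-ol
Conditions: K2CO3, MeOH, rt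
Reagents that add atoms: none
Why: Base-catalysed methanolysis of the alkynyl C–Si bond (protodesilylation) frees the terminal alkyne without affecting the allylic alcohol.

Step 5
Reactants: 7 (1S)-3-(but-3-yn-1-yl)-2,4,4-trimethylcyclohex-2-en-1-ol
Product: 9 (1S)-3-[(3E)-4-iodo-3-methylbut-3-en-1-yl]-2,4,4-trimethylcyclohex-2-en-1-ol, via alkenylalane 8 (not isolated)
Conditions: Me3Al (3 equiv), Cp2ZrCl2 (25 mol %), CH2Cl2, 0 °C to rt; then I2, THF, −30 °C
Reagents that add atoms: trimethylaluminium C[Al](C)C; iodine II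
Why: Negishi zirconium-catalysed carboalumination adds methyl and aluminium syn across the terminal alkyne with methyl on the internal carbon (alkenylalane 8, hydroxyl masked as its aluminium alkoxide), and iodinolysis with retention gives the E-alkenyl iodide.

Step 6
Reactants: 10 2-(2-bromoethyl)-1,3-dioxolane; 11 prop-2-yn-1-ol
Product: 14 (2Z)-4-(1,3-dioxolan-2-yl)-2-(iodomethylidene)butan-1-ol, via Grignard reagent 12 (not isolated), via alkenylmagnesium bromide 13 (not isolated)
Conditions: Mg, THF, rt; then 11, CuI (10 mol %), Et2O/THF, 0 °C to rt; then I2, −20 °C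
Reagents that add atoms: iodine II
Why: Copper-catalysed anti-carbomagnesiation of propargyl alcohol: the magnesium alkoxide directs the alkyl group of 12 to C2 and magnesium to C3 in a five-membered chelate (13), so iodinolysis with retention places iodine cis to the hydroxymethyl group (Z olefin).

Step 7
Reactants: 14 (2Z)-4-(1,3-dioxolan-2-yl)-2-(iodomethylidene)butan-1-ol
Product: 15 tert-butyl{[(2Z)-4-(1,3-dioxolan-2-yl)-2-(iodomethylidene)butyl]oxy}dimethylsilane
Conditions: TBSCl, imidazole, DMF, 0 °C to rt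
Reagents that add atoms: tert-butyldimethylsilyl chloride CC(C)(C)[Si](C)(C)Cl
Why: Silyl ether formation on the primary allylic alcohol removes the acidic proton before the metalation of step 8.

Step 8
Reactants: 15 tert-butyl{[(2Z)-4-(1,3-dioxolan-2-yl)-2-(iodomethylidene)butyl]oxy}dimethylsilane; 16 methyl (2S)-oxirane-2-carboxylate
Product: 19 methyl (2S,4Z)-2-(acetyloxy)-5-({[tert-butyl(dimethyl)silyl]oxy}methyl)-7-(1,3-dioxolan-2-yl)hept-4-enoate, via alkenylmagnesium chloride 17 (not isolated), via magnesium alkoxide 18 (not isolated)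
Conditions: i-PrMgCl·LiCl, THF, −20 °C to 0 °C; then CuI (10 mol %), 16, −40 °C to −10 °C; then Ac2O, DMAP (cat.), 0 °C
Reagents that add atoms: acetic anhydride CC(=O)OC(C)=O
Why: Iodine–magnesium exchange proceeds with retention of the Z geometry, copper-catalysed SN2 opening of the glycidate by 17 occurs at the unsubstituted C3 so that the C2 stereocentre of 16 is carried over unchanged, and alkoxide 18 is acetylated in the same flask (epoxide opening followed by O-acylation).

Step 9
Reactants: 19 methyl (2S,4Z)-2-(acetyloxy)-5-({[tert-butyl(dimethyl)silyl]oxy}methyl)-7-(1,3-dioxolan-2-yl)hept-4-enoate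
Product: 20 (5S)-5-[(2Z)-3-({[tert-butyl(dimethyl)silyl]oxy}methyl)-5-(1,3-dioxolan-2-yl)pent-2-en-1-yl]-4-hydroxyfuran-2(5H)-one
Conditions: LiN(SiMe3)2 (3 equiv), THF, −78 °C to 0 °C; then 1 M HCl
Reagents that add atoms: none
Why: Dieckmann-type cyclisation: the acetate enolate attacks the neighbouring methyl ester to close the five-membered tetronic acid, and the tetronate anion formed protects the C5 stereocentre from deprotonation.

Step 10
Reactants: 20 (5S)-5-[(2Z)-3-({[tert-butyl(dimethyl)silyl]oxy}methyl)-5-(1,3-dioxolan-2-yl)pent-2-en-1-yl]-4-hydroxyfuran-2(5H)-one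
Product: 21 (2S)-2-[(2Z)-3-({[tert-butyl(dimethyl)silyl]oxy}methyl)-5-(1,3-dioxolan-2-yl)pent-2-en-1-yl]-5-oxo-2,5-dihydrofuran-3-yl trifluoromethanesulfonate
Conditions: Tf2O, i-Pr2NEt, CH2Cl2, −78 °C
Reagents that add atoms: trifluoromethanesulfonic anhydride O=S(=O)(OS(=O)(=O)C(F)(F)F)C(F)(F)F
Why: O-Sulfonylation of the acidic 4-hydroxyl (enol triflate formation) gives an electron-poor alkenyl triflate for cross-coupling.

Step 11
Reactants: 21 (2S)-2-[(2Z)-3-({[tert-butyl(dimethyl)silyl]oxy}methyl)-5-(1,3-dioxolan-2-yl)pent-2-en-1-yl]-5-oxo-2,5-dihydrofuran-3-yl trifluoromethanesulfonate; 22 (tributylstannyl)methanol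
Product: 23 (5S)-5-[(2Z)-3-({[tert-butyl(dimethyl)silyl]oxy}methyl)-5-(1,3-dioxolan-2-yl)pent-2-en-1-yl]-4-(hydroxymethyl)furan-2(5H)-one
Conditions: Pd(PPh3)4 (5 mol %), LiCl, 1,4-dioxane, 90 °C
Reagents that add atoms: none
Why: Stille coupling: zerovalent palladium inserts into the enol triflate and the hydroxymethyl group is transferred from tin, which installs the C4 hydroxymethyl group under neutral conditions that do not epimerise C5.

Step 12
Reactants: 23 (5S)-5-[(2Z)-3-({[tert-butyl(dimethyl)silyl]oxy}methyl)-5-(1,3-dioxolan-2-yl)pent-2-en-1-yl]-4-(hydroxymethyl)furan-2(5H)-one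
Product: 24 (4Z)-4-({[tert-butyl(dimethyl)silyl]oxy}methyl)-6-[(2S)-3-(hydroxymethyl)-5-oxo-2,5-dihydrofuran-2-yl]hex-4-enal
Conditions: In(OTf)3 (2 mol %), acetone/H2O, rt
Reagents that add atoms: water O
Why: Lewis-acid-catalysed acetal hydrolysis under nearly neutral conditions frees the aldehyde while the allylic silyl ether and the butenolide remain.

Step 13
Reactants: 24 (4Z)-4-({[tert-butyl(dimethyl)silyl]oxy}methyl)-6-[(2S)-3-(hydroxymethyl)-5-oxo-2,5-dihydrofuran-2-yl]hex-4-enal
Product: 25 (4Z)-4-({[tert-butyl(dimethyl)silyl]oxy}methyl)-6-[(2S)-3-(hydroxymethyl)-5-oxo-2,5-dihydrofuran-2-yl]hex-4-enoic acid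
Conditions: NaClO2, NaH2PO4, 2-methylbut-2-ene, t-BuOH/H2O, 0 °C to rt
Reagents that add atoms: sodium chlorite [Na+].[O-]Cl=O
Why: Pinnick oxidation converts only the aldehyde to the carboxylic acid, the hypochlorite by-product being trapped by 2-methylbut-2-ene so that the olefins, the free hydroxymethyl group and the silyl ether are untouched.

Step 14
Reactants: 25 (4Z)-4-({[tert-butyl(dimethyl)silyl]oxy}methyl)-6-[(2S)-3-(hydroxymethyl)-5-oxo-2,5-dihydrofuran-2-yl]hex-4-enoic acid; 9 (1S)-3-[(3E)-4-iodo-3-methylbut-3-en-1-yl]-2,4,4-trimethylcyclohex-2-en-1-ol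
Product: 27 (5S)-5-[(2Z,6E)-3-({[tert-butyl(dimethyl)silyl]oxy}methyl)-9-[(3S)-3-hydroxy-2,6,6-trimethylcyclohex-1-en-1-yl]-7-methylnona-2,6-dien-1-yl]-4-(hydroxymethyl)furan-2(5H)-one, via N-hydroxyphthalimide ester 26 (not isolated)
Conditions: N-hydroxyphthalimide, N,N'-diisopropylcarbodiimide, DMF, rt; then 9, NiCl2·6H2O (10 mol %), 2,2'-bipyridine (10 mol %), AgNO3 (0.3 equiv), LiCl, DMF, Mg anode, reticulated vitreous carbon cathode, constant current, rt
Reagents that add atoms: none
Why: The acid is activated in the flask as redox-active ester 26; cathodically generated low-valent nickel (from NiCl2·6H2O and 2,2'-bipyridine) adds oxidatively to alkenyl iodide 9 with retention of the E geometry, while single-electron reduction of 26 releases CO2 and phthalimide anion and leaves a primary homoallyl radical on the carbon that becomes the allylic CH2. Capture of this radical by the alkenylnickel species and reductive elimination from the resulting trivalent nickel intermediate form the C(sp2)–C(sp3) bond. The closest known reaction type is the nickel-electrocatalytic decarboxylative alkenylation of N-hydroxyphthalimide esters with alkenyl halides at a silver-nanoparticle-coated cathode, which has been used to assemble polyene terpenoids. No ring is closed and no stereocentre is formed, and both existing stereocentres are remote from the radical. The step needs retention of both olefin geometries and chemoselectivity over the butenolide and the free hydroxyls; these are secured by the stereoretentive oxidative addition, by the mild potential at which the nickel mediator works, and by the fact that 3-exo closure of the homoallyl radical is reversible and unproductive.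

Step 15
Reactants: 27 (5S)-5-[(2Z,6E)-3-({[tert-butyl(dimethyl)silyl]oxy}methyl)-9-[(3S)-3-hydroxy-2,6,6-trimethylcyclohex-1-en-1-yl]-7-methylnona-2,6-dien-1-yl]-4-(hydroxymethyl)furan-2(5H)-one
Product: 28 (5S)-4-(hydroxymethyl)-5-[(2Z,6E)-3-(hydroxymethyl)-9-[(3S)-3-hydroxy-2,6,6-trimethylcyclohex-1-en-1-yl]-7-methylnona-2,6-dien-1-yl]furan-2(5H)-one
Conditions: HF·pyridine, pyridine, THF, 0 °C to rt
Reagents that add atoms: none
Why: Fluoride-mediated desilylation under buffered acidic conditions removes the one silyl ether without base-induced epimerisation at C5 of the butenolide or ionisation of the ring allylic alcohol.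

Compound list
1 | (4-bromobut-1-yn-1-yl)trimethylsilane | C[Si](C)(C)C#CCCBr | starting material
2 | 2,6,6-trimethylcyclohex-2-en-1-one | CC1=CCCC(C)(C)C1=O | starting material
3 | [4-(trimethylsilyl)but-3-yn-1-yl]lithium | [Li]CCC#C[Si](C)(C)C | intermediate
4 | 2,6,6-trimethyl-1-[4-(trimethylsilyl)but-3-yn-1-yl]cyclohex-2-en-1-ol (racemic) | CC1=CCCC(C)(C)C1(O)CCC#C[Si](C)(C)C | intermediate
5 | 2,4,4-trimethyl-3-[4-(trimethylsilyl)but-3-yn-1-yl]cyclohex-2-en-1-one | CC1=C(CCC#C[Si](C)(C)C)C(C)(C)CCC1=O | intermediate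
6 | (1S)-2,4,4-trimethyl-3-[4-(trimethylsilyl)but-3-yn-1-yl]cyclohex-2-en-1-ol | CC1=C(CCC#C[Si](C)(C)C)C(C)(C)CC[C@@H]1O | intermediate
7 | (1S)-3-(but-3-yn-1-yl)-2,4,4-trimethylcyclohex-2-en-1-ol | CC1=C(CCC#C)C(C)(C)CC[C@@H]1O | intermediate
8 | dimethylaluminium alkoxide of (1S)-3-[(3E)-4-(dimethylalumanyl)-3-methylbut-3-en-1-yl]-2,4,4-trimethylcyclohex-2-en-1-ol | CC1=C(CC/C(C)=C/[Al](C)C)C(C)(C)CC[C@@H]1O[Al](C)C | intermediate
9 | (1S)-3-[(3E)-4-iodo-3-methylbut-3-en-1-yl]-2,4,4-trimethylcyclohex-2-en-1-ol | CC1=C(CC/C(C)=C/I)C(C)(C)CC[C@@H]1O | intermediate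
10 | 2-(2-bromoethyl)-1,3-dioxolane | BrCCC1OCCO1 | starting material
11 | prop-2-yn-1-ol | C#CCO | starting material
12 | [2-(1,3-dioxolan-2-yl)ethyl]magnesium bromide | Br[Mg]CCC1OCCO1 | intermediate
13 | bromomagnesium (2Z)-3-(bromomagnesio)-2-[2-(1,3-dioxolan-2-yl)ethyl]prop-2-en-1-olate | Br[Mg]/C=C(\CO[Mg]Br)CCC1OCCO1 | intermediate
14 | (2Z)-4-(1,3-dioxolan-2-yl)-2-(iodomethylidene)butan-1-ol | OC/C(=C\I)CCC1OCCO1 | intermediate
15 | tert-butyl{[(2Z)-4-(1,3-dioxolan-2-yl)-2-(iodomethylidene)butyl]oxy}dimethylsilane | CC(C)(C)[Si](C)(C)OC/C(=C\I)CCC1OCCO1 | intermediate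
16 | methyl (2S)-oxirane-2-carboxylate | COC(=O)[C@@H]1CO1 | starting material
17 | [(1Z)-2-({[tert-butyl(dimethyl)silyl]oxy}methyl)-4-(1,3-dioxolan-2-yl)but-1-en-1-yl]magnesium chloride | Cl[Mg]/C=C(\CO[Si](C)(C)C(C)(C)C)CCC1OCCO1 | intermediate
18 | chloromagnesium alkoxide of methyl (2S,4Z)-5-({[tert-butyl(dimethyl)silyl]oxy}methyl)-7-(1,3-dioxolan-2-yl)-2-hydroxyhept-4-enoate | COC(=O)[C@@H](O[Mg]Cl)C/C=C(\CO[Si](C)(C)C(C)(C)C)CCC1OCCO1 | intermediate
19 | methyl (2S,4Z)-2-(acetyloxy)-5-({[tert-butyl(dimethyl)silyl]oxy}methyl)-7-(1,3-dioxolan-2-yl)hept-4-enoate | COC(=O)[C@@H](OC(C)=O)C/C=C(\CO[Si](C)(C)C(C)(C)C)CCC1OCCO1 | intermediate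
20 | (5S)-5-[(2Z)-3-({[tert-butyl(dimethyl)silyl]oxy}methyl)-5-(1,3-dioxolan-2-yl)pent-2-en-1-yl]-4-hydroxyfuran-2(5H)-one | C1(CC/C(CO[Si](C)(C)C(C)(C)C)=C/C[C@@H]2OC(=O)C=C2O)OCCO1 | intermediate
21 | (2S)-2-[(2Z)-3-({[tert-butyl(dimethyl)silyl]oxy}methyl)-5-(1,3-dioxolan-2-yl)pent-2-en-1-yl]-5-oxo-2,5-dihydrofuran-3-yl trifluoromethanesulfonate | C1(CC/C(CO[Si](C)(C)C(C)(C)C)=C/C[C@@H]2OC(=O)C=C2OS(=O)(=O)C(F)(F)F)OCCO1 | intermediate
22 | (tributylstannyl)methanol | CCCC[Sn](CCCC)(CCCC)CO | starting material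
23 | (5S)-5-[(2Z)-3-({[tert-butyl(dimethyl)silyl]oxy}methyl)-5-(1,3-dioxolan-2-yl)pent-2-en-1-yl]-4-(hydroxymethyl)furan-2(5H)-one | C1(CC/C(CO[Si](C)(C)C(C)(C)C)=C/C[C@@H]2OC(=O)C=C2CO)OCCO1 | intermediate
24 | (4Z)-4-({[tert-butyl(dimethyl)silyl]oxy}methyl)-6-[(2S)-3-(hydroxymethyl)-5-oxo-2,5-dihydrofuran-2-yl]hex-4-enal | O=CCC/C(CO[Si](C)(C)C(C)(C)C)=C/C[C@@H]1OC(=O)C=C1CO | intermediate
25 | (4Z)-4-({[tert-butyl(dimethyl)silyl]oxy}methyl)-6-[(2S)-3-(hydroxymethyl)-5-oxo-2,5-dihydrofuran-2-yl]hex-4-enoic acid | OC(=O)CC/C(CO[Si](C)(C)C(C)(C)C)=C/C[C@@H]1OC(=O)C=C1CO | intermediate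
26 | 1,3-dioxoisoindolin-2-yl (4Z)-4-({[tert-butyl(dimethyl)silyl]oxy}methyl)-6-[(2S)-3-(hydroxymethyl)-5-oxo-2,5-dihydrofuran-2-yl]hex-4-enoate | O=C(CC/C(CO[Si](C)(C)C(C)(C)C)=C/C[C@@H]1OC(=O)C=C1CO)ON1C(=O)c2ccccc2C1=O | intermediate
27 | (5S)-5-[(2Z,6E)-3-({[tert-butyl(dimethyl)silyl]oxy}methyl)-9-[(3S)-3-hydroxy-2,6,6-trimethylcyclohex-1-en-1-yl]-7-methylnona-2,6-dien-1-yl]-4-(hydroxymethyl)furan-2(5H)-one | CC1=C(CC/C(C)=C/CC/C(CO[Si](C)(C)C(C)(C)C)=C/C[C@@H]2OC(=O)C=C2CO)C(C)(C)CC[C@@H]1O | intermediate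
28 | (5S)-4-(hydroxymethyl)-5-[(2Z,6E)-3-(hydroxymethyl)-9-[(3S)-3-hydroxy-2,6,6-trimethylcyclohex-1-en-1-yl]-7-methylnona-2,6-dien-1-yl]furan-2(5H)-one | CC1=C(CC/C(C)=C/CC/C(=C/C[C@@H]2OC(=O)C=C2CO)CO)C(C)(C)CC[C@@H]1O | target

Total step count: 15 (steps 1–5 for iodide 9, steps 6–13 for acid 25, steps 14 and 15).
Longest linear sequence: 10 steps (steps 6–15, from 10 and 11 to 28).

Steps most likely to fail

Step 14. What may go wrong: the alkenyl iodide is used up by protodehalogenation or homocoupling, or the butenolide is reduced at the cathode, before the alkyl radical is captured. Fallback (redox-neutral, no electrolysis): from 9, deprotonation and lithium–iodine exchange (t-BuLi, 3 equiv, Et2O, −78 °C) followed by ZnCl2 give the alkenylzinc chloride F1. Ester 26, this time isolated, is then coupled with it under thermal nickel catalysis (Ni(acac)2, 2,2'-bipyridine, THF/DMF, rt; decarboxylative Negishi-type alkenylation), which returns to 27.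

Step 11. What may go wrong: transfer of the sp3 hydroxymethyl group from tin is slow, so the enol triflate is hydrolysed back to the tetronic acid or reduced. Fallback: from 21, palladium-catalysed reductive carbonylation (Pd(PPh3)4, CO, Bu3SnH, THF, 50 °C) gives the 4-formylbutenolide F2. Luche reduction of the aldehyde (NaBH4, CeCl3·7H2O, MeOH, −78 °C) returns to 23.

Step 8. What may go wrong: iodine–magnesium exchange is incomplete, or the alkenylmagnesium attacks the ester carbonyl in place of the epoxide. Fallback (radical C–C bond formation from the chiral pool): commercial (S)-2,2-dimethyl-5-oxo-1,3-dioxolane-4-acetic acid, derived from (S)-malic acid, is converted with N-hydroxyphthalimide and N,N'-diisopropylcarbodiimide into the redox-active ester F3. This is coupled with 15 under the electrochemical conditions of step 14 to give the dioxolanone F4. Methanolysis (K2CO3, MeOH, 0 °C) gives the α-hydroxy ester F5, and acetylation (Ac2O, pyridine) returns to 19.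

Further compounds
F1 | step 14 | lithium alkoxide of (1S)-3-[(3E)-4-(chlorozincio)-3-methylbut-3-en-1-yl]-2,4,4-trimethylcyclohex-2-en-1-ol | CC1=C(CC/C(C)=C/[Zn]Cl)C(C)(C)CC[C@@H]1O[Li]
F2 | step 11 | (2S)-2-[(2Z)-3-({[tert-butyl(dimethyl)silyl]oxy}methyl)-5-(1,3-dioxolan-2-yl)pent-2-en-1-yl]-5-oxo-2,5-dihydrofuran-3-carbaldehyde | C1(CC/C(CO[Si](C)(C)C(C)(C)C)=C/C[C@@H]2OC(=O)C=C2C=O)OCCO1
F3 | step 8 | 1,3-dioxoisoindolin-2-yl [(4S)-2,2-dimethyl-5-oxo-1,3-dioxolan-4-yl]acetate | CC1(C)OC(=O)[C@H](CC(=O)ON2C(=O)c3ccccc3C2=O)O1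
F4 | step 8 | (5S)-5-[(2Z)-3-({[tert-butyl(dimethyl)silyl]oxy}methyl)-5-(1,3-dioxolan-2-yl)pent-2-en-1-yl]-2,2-dimethyl-1,3-dioxolan-4-one | CC1(C)OC(=O)[C@H](C/C=C(\CO[Si](C)(C)C(C)(C)C)CCC2OCCO2)O1
F5 | step 8 | methyl (2S,4Z)-5-({[tert-butyl(dimethyl)silyl]oxy}methyl)-7-(1,3-dioxolan-2-yl)-2-hydroxyhept-4-enoate | COC(=O)[C@@H](O)C/C=C(\CO[Si](C)(C)C(C)(C)C)CCC1OCCO1
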